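**Plan**
1. Cuts (target numbered as a cyclohepta[b]furan-2-one: O1, C2, C3, C3a, C4–C8, C8a): first the lactone bond O1–C8a, then the ring bonds C4–C5 and C3a–C8a together, then the C7 side chain, the C8–O bond and the C6 methyl.
2. Enabling feature: C5 and C8a both carry oxygen and sit 1,4 across the two-carbon unit C4–C3a of the seven-membered ring; their C–O bonds are trans and the lactone is cis-fused. An oxygen bridge between them turns the ring into an 8-oxabicyclo[3.2.1]octane, the [5+2] adduct of a 3-oxidopyrylium (C5–C6–C7–C8–C8a plus the bridge oxygen) and a vinyl ketone (C4=C3a).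
3. Forward order: pyromeconic acid gives a 4-methoxy-3-oxidopyrylium; one cycloaddition closes the carbocycle as the oxabicycle; the three-carbon bridge is dressed from its convex face (C6 methyl, C7 ketone, C8 ester); the C7 side chain is added; the acrylic acid is unveiled; opening of the bridge by that acid closes the lactone last.
4. Stereochemistry: absolute configuration comes from (R)-glyceraldehyde acetonide (a traceless handle on the vinyl ketone: its carbonyl carbon becomes C3, its dioxolane CH the lactone carbonyl C2), from (R)-pent-4-yn-2-ol and from (S)-2-methylbutanoic anhydride. C3a comes from the endo cycloaddition, C5 from the bridge, C6/C7/C8 from convex-face attack on the rigid bicycle, C8a from SN2 inversion.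

Key step: step 4

Locants: the oxabicycles keep one numbering throughout (C1–C7, O8), with C1 = target C5, C2 = C6, C3 = C7, C4 = C8, C5 = C8a, C6 = C3a, C7 = C4; "syn" and "anti" refer to the side of the carbocycle that carries O8.
Assumption: 1, 3, 12 and 14 are taken as purchasable.

**Step 1**
Reactants: 1 pyromeconic acid
Product: 2 3-hydroxy-4-methoxypyrylium triflate
Conditions: MeOTf (1.2 equiv), CH2Cl2, 40 °C; precipitation with Et2O
Reagents that add atoms: methyl trifluoromethanesulfonate, COS(=O)(=O)C(F)(F)F
Why: The pyranone carbonyl oxygen is the most nucleophilic site and is methylated to the aromatic hydroxypyrylium salt, the bench-stable precursor of the oxidopyrylium ylide.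

**Step 2**
Reactants: 3 (R)-glyceraldehyde acetonide
Product: 4 allylic alcohol (both carbinol epimers)
Conditions: CH2=CHMgBr, THF, −78 °C; aq. NH4Cl
Reagents that add atoms: vinylmagnesium bromide, C=C[Mg]Br
Why: Grignard 1,2-addition to the aldehyde; the new carbinol centre is oxidised away in the next step, so its configuration is irrelevant.

**Step 3**
Reactants: 4 allylic alcohol
Product: 5 vinyl ketone
Conditions: Dess–Martin periodinane, NaHCO3, CH2Cl2, 0 °C; used at once
Reagents that add atoms: none
Why: Dess–Martin oxidation under buffered, base-free conditions should give the vinyl ketone without racemising the α-alkoxy stereocentre.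

**Step 4**
Reactants: 2 3-hydroxy-4-methoxypyrylium triflate; 5 vinyl ketone
Product: 7 endo cycloadduct, via 4-methoxy-3-oxidopyrylium 6 (not isolated)
Conditions: 2 (1.5 equiv), PhNMe2 (1.6 equiv), 5 (1.0 equiv), CH2Cl2, 0 °C to 40 °C; chromatography
Reagents that add atoms: none
Why: N,N-Dimethylaniline deprotonates 2 to the ylide 6, whose C2 and C6 add suprafacially across the vinyl group of 5 in a concerted, thermally allowed 6π-electron [5+2] cycloaddition of the 1,3-dipolar type; the closest known reaction type is the intermolecular cycloaddition of base-generated 3-oxidopyrylium and 4-methoxy-3-oxidopyrylium ylides with acrylates and vinyl ketones. The single event closes the seven-membered carbocycle by bonding both ends of the five-carbon pyrylium unit to the alkene at once (and with it the tetrahydrofuran and dihydropyranone rings of the oxabicyclo-octene), so the oxygen bridge is necessarily cis on C1 and C5. The acyl group should end on C6, next to the bridgehead remote from the C2 ketone, because the largest HOMO coefficient of the ylide lies on the carbon adjacent to the oxide, which bonds to the unsubstituted enone terminus. The C6 centre is set by the endo orientation of the acyl group under the pyrylium π-system (secondary orbital overlap), and the absolute sense of C1, C5 and C6 by approach to the enone face left open by the dioxolane. The step needs regio-, endo- and facial selectivity: the first is secured electronically, the other two are only biased, so 7 is to be separated from its exo and facial isomers, which are diastereomers because the dioxolane centre is enantiopure.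

**Step 5**
Reactants: 7 endo cycloadduct
Product: 8 bis-methylidene diene
Conditions: Cp2TiMe2 (4 equiv), toluene/THF, 70 °C, dark
Reagents that add atoms: dimethyltitanocene Cp2TiMe2, C[Ti](C)(C1C=CC=C1)C1C=CC=C1
Why: Petasis methylenation is neutral and not Lewis acidic, so both ketones should become 1,1-disubstituted alkenes without epimerising C6 or ionising the allylic enol-ether bridge; the ring carbonyl carbon is thereby prepared for its methyl group and the side-chain carbonyl carbon receives the future exocyclic methylene.

**Step 6**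
Reactants: 8 bis-methylidene diene
Product: 10 hydroxy enone, via methoxy epoxide 9 (not isolated)
Conditions: DMDO (1.05 equiv), acetone/CH2Cl2, −78 to −40 °C; then THF/pH 5 buffer, 0 °C
Reagents that add atoms: dimethyldioxirane, CC1(C)OO1; water, O
Why: Rubottom-type oxidation: DMDO should epoxidise the most electron-rich double bond (the enol ether) from the convex face remote from the C6–C7 bridge and its endo substituent, and mild hydrolysis of the alkoxy epoxide unveils the C3 ketone with the new C4 hydroxyl syn to the oxygen bridge.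

**Step 7**
Reactants: 10 hydroxy enone
Product: 11 hydroxy ketone
Conditions: [(Ph3P)CuH]6 (Stryker's reagent, 0.35 equiv), H2O (5 equiv), THF, rt
Reagents that add atoms: none
Why: Copper hydride conjugate reduction is selective for the exocyclic enone over the isolated alkene, and protonation of the copper enolate at C2 from the convex face should leave the methyl group equatorial (anti to O8), which is also the thermodynamic epimer.

**Step 8**
Reactants: 11 hydroxy ketone; 12 (S)-2-methylbutanoic anhydride
Product: 13 keto ester
Conditions: 12 (1.5 equiv), pyridine, DMAP (0.2 equiv), CH2Cl2, 0 °C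
Reagents that add atoms: none
Why: DMAP-catalysed acylation of the only free hydroxyl with the preformed enantiopure anhydride avoids a ketene pathway (no racemisation of the acyl centre), and the cold, weakly basic medium should spare the epimerisable α-acyloxy ketone.

**Step 9**
Reactants: 14 (R)-pent-4-yn-2-ol
Product: 15 silyl ether
Conditions: TBSCl, imidazole, DMF, rt
Reagents that add atoms: tert-butyldimethylsilyl chloride, CC(C)(C)[Si](C)(C)Cl
Why: Standard silylation of the secondary alcohol; the stereocentre is not touched.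

**Step 10**
Reactants: 15 silyl ether
Product: 17 vinyl bromide, via bromoalkenylborane 16 (not isolated)
Conditions: B-bromo-9-BBN, CH2Cl2, 0 °C; then AcOH, 0 °C to rt; aq. NaHCO3
Reagents that add atoms: B-bromo-9-borabicyclo[3.3.1]nonane, BrB1C2CCCC1CCC2
Why: Syn bromoboration of the terminal alkyne places boron on the terminal carbon and bromine on the internal one, and protodeboronation with acetic acid leaves the 2-bromo-1-alkene.

**Step 11**
Reactants: 17 vinyl bromide; 13 keto ester
Product: 20 tertiary alcohol, via alkenyllithium 18 (not isolated), via alkenylcerium dichloride 19 (not isolated)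
Conditions: 17, t-BuLi (2.0 equiv), Et2O, −78 °C; anhydrous CeCl3, THF, −78 °C; then 13, −78 °C; aq. NH4Cl
Reagents that add atoms: none
Why: Bromine–lithium exchange and transmetalation give a weakly basic organocerium reagent that should add 1,2 to the hindered, enolisable ketone faster than to the ester, from the convex face because the C6–C7 bridge and its endo substituent block the other one, so the new chain is equatorial (syn to O8) and the tertiary hydroxyl axial (anti).

**Step 12**
Reactants: 20 tertiary alcohol
Product: 21 vicinal diol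
Conditions: AcOH/H2O (4:1), 40 °C
Reagents that add atoms: none
Why: Mild aqueous acid should hydrolyse the terminal isopropylidene acetal faster than it cleaves the secondary silyl ether or ionises the tertiary allylic alcohol.

**Step 13**
Reactants: 21 vicinal diol
Product: 22 enal
Conditions: NaIO4, THF/pH 7 buffer, 0 °C
Reagents that add atoms: none
Why: Malaprade glycol cleavage of the only vicinal diol removes the last carbon of the handle as formaldehyde and leaves the 2-substituted acrolein.

**Step 14**
Reactants: 22 enal
Product: 23 acrylic acid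
Conditions: NaClO2, NaH2PO4, 2-methylbut-2-ene (excess), t-BuOH/H2O, 0 °C
Reagents that add atoms: sodium chlorite, [Na+].[O-]Cl=O
Why: Pinnick oxidation converts the enal into the acrylic acid without touching the alkenes, the scavenger alkene consuming the hypochlorous acid.

**Step 15**
Reactants: 23 acrylic acid
Product: 25 keto acid, via ozonide 24 (not isolated)
Conditions: O3 (1.1 equiv as a cold CH2Cl2 solution), CH2Cl2, −78 °C; then PPh3, −78 °C to rt
Reagents that add atoms: ozone, [O-][O+]=O
Why: Ozone attacks the electron-rich 1,1-dialkyl alkene far faster than the electron-poor acrylic acid double bond, and reductive work-up of the ozonide gives the α-hydroxy ketone of the side chain.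

**Step 16**
Reactants: 25 keto acid
Product: 28 target, via trimethylsilyl ester 26 (not isolated), via silylated lactone 27 (not isolated)
Conditions: BSA (5 equiv), CH2Cl2, rt; TMSOTf (0.3 to 1.0 equiv), −40 to 0 °C; then aq. HF, MeCN, 0 °C
Reagents that add atoms: none
Why: Proposed new method: silylation gives ester 26; TMSOTf reversibly silylates the bridging ether oxygen O8 to an oxonium ion, and the ester carbonyl oxygen, held on the endo face antiperiplanar to the C5–O8 bond, attacks C5 from the rear in a 5-exo-tet SN2 displacement, after which the silyl group of the acyloxonium passes to triflate and regenerates TMSOTf; this inverts C5 (target C8a) to give the cis-fused α-methylene lactone while O8 stays on C1 (target C5) as the silylated hydroxyl, which is the trans relation of the target; the other carbonyl groups cannot reach the rear of either bridge carbon and a tertiary carbinol next to a ketone does not ionise; the closest known reaction types are the acid-catalysed acetolysis of 1,4-epoxycycloalkanes (SN2 opening of an O-activated bridged ether with inversion) and lactonisation by a neighbouring carboxyl group on an onium-activated carbon as in halolactonisation; aqueous HF then removes the three silyl groups.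

**Compound list**
1 | 3-hydroxy-4H-pyran-4-one (pyromeconic acid) | O=C1C=COC=C1O | starting material
2 | 3-hydroxy-4-methoxypyrylium trifluoromethanesulfonate | COC1=C(O)C=[O+]C=C1.[O-]S(=O)(=O)C(F)(F)F | intermediate
3 | (4R)-2,2-dimethyl-1,3-dioxolane-4-carbaldehyde | O=C[C@H]1COC(C)(C)O1 | starting material
4 | 1-[(4R)-2,2-dimethyl-1,3-dioxolan-4-yl]prop-2-en-1-ol, both carbinol epimers | C=CC(O)[C@H]1COC(C)(C)O1 | intermediate
5 | 1-[(4R)-2,2-dimethyl-1,3-dioxolan-4-yl]prop-2-en-1-one | C=CC(=O)[C@H]1COC(C)(C)O1 | intermediate
6 | 4-methoxypyrylium-3-olate (4-methoxy-3-oxidopyrylium ylide) | COC1=C([O-])C=[O+]C=C1 | intermediate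
7 | (1R,5R,6R)-6-{[(4R)-2,2-dimethyl-1,3-dioxolan-4-yl]carbonyl}-3-methoxy-8-oxabicyclo[3.2.1]oct-3-en-2-one; acyl group endo (anti to O8) | O1[C@H]2[C@H](C(=O)[C@H]3COC(C)(C)O3)C[C@@H]1C(=O)C(OC)=C2 | intermediate
8 | (1R,5S,6S)-6-{1-[(4S)-2,2-dimethyl-1,3-dioxolan-4-yl]ethenyl}-3-methoxy-2-methylidene-8-oxabicyclo[3.2.1]oct-3-ene | O1[C@H]2[C@H](C(=C)[C@H]3COC(C)(C)O3)C[C@@H]1C(=C)C(OC)=C2 | intermediate
9 | 3,4-epoxide of 8 (3-methoxy oxirane, oxirane oxygen syn to O8) | O1[C@H]2[C@H](C(=C)[C@H]3COC(C)(C)O3)C[C@@H]1C(=C)[C@@]4(OC)O[C@@H]24 | intermediate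
10 | (1R,4S,5S,6S)-6-{1-[(4S)-2,2-dimethyl-1,3-dioxolan-4-yl]ethenyl}-4-hydroxy-2-methylidene-8-oxabicyclo[3.2.1]octan-3-one; 4-OH syn to O8 | O1[C@H]2[C@H](C(=C)[C@H]3COC(C)(C)O3)C[C@@H]1C(=C)C(=O)[C@H]2O | intermediate
11 | (1R,2S,4S,5S,6S)-6-{1-[(4S)-2,2-dimethyl-1,3-dioxolan-4-yl]ethenyl}-4-hydroxy-2-methyl-8-oxabicyclo[3.2.1]octan-3-one; 2-methyl anti, 4-OH syn to O8 | O1[C@H]2[C@H](C(=C)[C@H]3COC(C)(C)O3)C[C@@H]1[C@H](C)C(=O)[C@H]2O | intermediate
12 | (2S)-2-methylbutanoic anhydride | CC[C@H](C)C(=O)OC(=O)[C@@H](C)CC | starting material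
13 | (1R,2S,4S,5S,6S)-6-{1-[(4S)-2,2-dimethyl-1,3-dioxolan-4-yl]ethenyl}-2-methyl-3-oxo-8-oxabicyclo[3.2.1]octan-4-yl (2S)-2-methylbutanoate | O1[C@H]2[C@H](C(=C)[C@H]3COC(C)(C)O3)C[C@@H]1[C@H](C)C(=O)[C@H]2OC(=O)[C@@H](C)CC | intermediate
14 | (2R)-pent-4-yn-2-ol | C#CC[C@@H](C)O | starting material
15 | tert-butyldimethyl{[(2R)-pent-4-yn-2-yl]oxy}silane | C#CC[C@@H](C)O[Si](C)(C)C(C)(C)C | intermediate
16 | 9-[(1Z,4R)-2-bromo-4-(tert-butyldimethylsilyloxy)pent-1-en-1-yl]-9-borabicyclo[3.3.1]nonane | Br/C(C[C@@H](C)O[Si](C)(C)C(C)(C)C)=C\B1C2CCCC1CCC2 | intermediate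
17 | {[(2R)-4-bromopent-4-en-2-yl]oxy}(tert-butyl)dimethylsilane | C=C(Br)C[C@@H](C)O[Si](C)(C)C(C)(C)C | intermediate
18 | [(4R)-4-(tert-butyldimethylsilyloxy)pent-1-en-2-yl]lithium | [Li]C(=C)C[C@@H](C)O[Si](C)(C)C(C)(C)C | intermediate
19 | dichloro[(4R)-4-(tert-butyldimethylsilyloxy)pent-1-en-2-yl]cerium | Cl[Ce](Cl)C(=C)C[C@@H](C)O[Si](C)(C)C(C)(C)C | intermediate
20 | (1R,2S,3R,4S,5S,6S)-3-[(4R)-4-(tert-butyldimethylsilyloxy)pent-1-en-2-yl]-6-{1-[(4S)-2,2-dimethyl-1,3-dioxolan-4-yl]ethenyl}-3-hydroxy-2-methyl-8-oxabicyclo[3.2.1]octan-4-yl (2S)-2-methylbutanoate; 3-OH anti, 3-alkenyl syn to O8 | O1[C@H]2[C@H](C(=C)[C@H]3COC(C)(C)O3)C[C@@H]1[C@H](C)[C@@](O)(C(=C)C[C@@H](C)O[Si](C)(C)C(C)(C)C)[C@H]2OC(=O)[C@@H](C)CC | intermediate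
21 | analogue of 20 with 6-[(3S)-3,4-dihydroxybut-1-en-2-yl] in place of the dioxolanyl-ethenyl group | O1[C@H]2[C@H](C(=C)[C@H](O)CO)C[C@@H]1[C@H](C)[C@@](O)(C(=C)C[C@@H](C)O[Si](C)(C)C(C)(C)C)[C@H]2OC(=O)[C@@H](C)CC | intermediate
22 | analogue of 20 with 6-(3-oxoprop-1-en-2-yl) (2-substituted acrolein) | O1[C@H]2[C@H](C(=C)C=O)C[C@@H]1[C@H](C)[C@@](O)(C(=C)C[C@@H](C)O[Si](C)(C)C(C)(C)C)[C@H]2OC(=O)[C@@H](C)CC | intermediate
23 | 2-[(1R,2S,3R,4S,5S,6S)-3-[(4R)-4-(tert-butyldimethylsilyloxy)pent-1-en-2-yl]-3-hydroxy-2-methyl-4-{[(2S)-2-methylbutanoyl]oxy}-8-oxabicyclo[3.2.1]octan-6-yl]prop-2-enoic acid | O1[C@H]2[C@H](C(=C)C(=O)O)C[C@@H]1[C@H](C)[C@@](O)(C(=C)C[C@@H](C)O[Si](C)(C)C(C)(C)C)[C@H]2OC(=O)[C@@H](C)CC | intermediate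
24 | ozonide (1,2,4-trioxolane) of 23 at the alkene on C3; trioxolane carbon unassigned | O1[C@H]2[C@H](C(=C)C(=O)O)C[C@@H]1[C@H](C)[C@@](O)(C3(C[C@@H](C)O[Si](C)(C)C(C)(C)C)OCOO3)[C@H]2OC(=O)[C@@H](C)CC | intermediate
25 | 2-[(1R,2S,3S,4S,5S,6S)-3-[(3R)-3-(tert-butyldimethylsilyloxy)butanoyl]-3-hydroxy-2-methyl-4-{[(2S)-2-methylbutanoyl]oxy}-8-oxabicyclo[3.2.1]octan-6-yl]prop-2-enoic acid | O1[C@H]2[C@H](C(=C)C(=O)O)C[C@@H]1[C@H](C)[C@@](O)(C(=O)C[C@@H](C)O[Si](C)(C)C(C)(C)C)[C@H]2OC(=O)[C@@H](C)CC | intermediate
26 | trimethylsilyl ester and 3-O-trimethylsilyl ether of 25 | O1[C@H]2[C@H](C(=C)C(=O)O[Si](C)(C)C)C[C@@H]1[C@H](C)[C@@](O[Si](C)(C)C)(C(=O)C[C@@H](C)O[Si](C)(C)C(C)(C)C)[C@H]2OC(=O)[C@@H](C)CC | intermediate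
27 | the target carrying trimethylsilyl ethers on the C5 and C7 hydroxyls and the TBS ether on the side-chain hydroxyl | C=C1C(=O)O[C@@H]2[C@H]1C[C@@H](O[Si](C)(C)C)[C@H](C)[C@@](O[Si](C)(C)C)(C(=O)C[C@@H](C)O[Si](C)(C)C(C)(C)C)[C@H]2OC(=O)[C@@H](C)CC | intermediate
28 | [(3aS,5R,6S,7S,8S,8aR)-5,7-dihydroxy-7-[(3R)-3-hydroxybutanoyl]-6-methyl-3-methylidene-2-oxooctahydro-2H-cyclohepta[b]furan-8-yl] (2S)-2-methylbutanoate (CNP0291806.4) | C=C1C(=O)O[C@@H]2[C@H]1C[C@@H](O)[C@H](C)[C@@](O)(C(=O)C[C@@H](C)O)[C@H]2OC(=O)[C@@H](C)CC | target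

**Totals**
Total step count: 16. Longest linear sequence: 13 steps (from 3: steps 2 to 8 and 11 to 16).

**Steps most likely to fail**

1. Step 16 (Proposed new method). The silyl triflate may bind the carbonyl oxygens instead of the bridging ether, so that rearward displacement at the secondary bridge carbon is too slow and the silylated ketol and β-silyloxy ketone are lost to acyloin shift or elimination first. The fallback uses known chemistry; it sets out from 25 and comes back at 28. Dimethylboron bromide (Me2BBr, Et3N, CH2Cl2, −78 °C) should cleave the bridged ether by bromide attack with inversion at the less hindered bridge carbon, the one not flanked by the acyloxy group (target C5), to give the bromo hydroxy acid F1, in which the hydroxyl on target C8a keeps the face of the former bridge. Mitsunobu lactonisation (PPh3, DIAD, THF, 0 °C) then closes the lactone with inversion at C8a to give the bromo lactone F2. Displacement of the bromide with inversion by cesium formate (HCO2Cs, DMF, 40 °C) gives the formate F3. Aqueous HF in MeCN followed by brief KHCO3 in MeOH at 0 °C removes the silyl and formyl groups to give 28.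

2. Step 4. A weak endo preference and weak facial discrimination by the remote dioxolane centre may give four cycloadducts from which 7 is hard to isolate, and dimerisation of the ylide may outrun addition to the hindered enone. The fallback removes the endo/exo question by using an alkyne; it sets out from 3 and 2 and comes back at 7. Ethynylmagnesium bromide (HC≡CMgBr, THF, −78 °C) adds to 3 to give the propargylic alcohol F4, and Dess–Martin oxidation gives the ynone F5. Cycloaddition of 2 with F5 (PhNMe2, CH2Cl2, rt to 40 °C) can give only two diastereomeric oxabicyclo-octadienones, from which the dienone cycloadduct F6 is separated. Hydrogenation of its strained, acyl-conjugated C6=C7 bond (H2, Pd/C, EtOAc, 0 °C, one equivalent) from the face that carries O8 then delivers 7 with the acyl group endo by necessity.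

3. Step 11. The organometallic reagent may enolise the ketone (opening the β-alkoxy ketone bridge), attack the neighbouring ester, or lose facial selectivity because the axial acyloxy group hinders the convex-face trajectory. The fallback reverses the order of acylation and carbon–carbon bond formation; it sets out from 11 and comes back at 20. The organocerium reagent 19 (3 equiv, THF, −78 °C) is added to the free hydroxy ketone 11, where no ester is present and the cerium alkoxide of the C4 hydroxyl holds the reagent on the convex face, to give the diol F7. Acylation of its secondary hydroxyl with 12 (pyridine, DMAP, CH2Cl2, 0 °C; the tertiary hydroxyl is inert) then gives 20.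

**Further compounds**
F1 | step 16 | 2-substituted prop-2-enoic acid: open hydroxy acid of the TBS-protected target with bromine on target C5 (inverted, anti to the former bridge) and free hydroxyl on target C8a (face of the former bridge) | OC(=O)C(=C)[C@@H]1C[C@H](Br)[C@H](C)[C@@](O)(C(=O)C[C@@H](C)O[Si](C)(C)C(C)(C)C)[C@@H](OC(=O)[C@@H](C)CC)[C@H]1O
F2 | step 16 | TBS-protected target lactone with bromine in place of the C5 hydroxyl (C5 epimeric position) | C=C1C(=O)O[C@@H]2[C@H]1C[C@H](Br)[C@H](C)[C@@](O)(C(=O)C[C@@H](C)O[Si](C)(C)C(C)(C)C)[C@H]2OC(=O)[C@@H](C)CC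
F3 | step 16 | TBS-protected target lactone with the C5 hydroxyl as its formate | C=C1C(=O)O[C@@H]2[C@H]1C[C@@H](OC=O)[C@H](C)[C@@](O)(C(=O)C[C@@H](C)O[Si](C)(C)C(C)(C)C)[C@H]2OC(=O)[C@@H](C)CC
F4 | step 4 | 1-[(4R)-2,2-dimethyl-1,3-dioxolan-4-yl]prop-2-yn-1-ol, both carbinol epimers | C#CC(O)[C@H]1COC(C)(C)O1
F5 | step 4 | 1-[(4R)-2,2-dimethyl-1,3-dioxolan-4-yl]prop-2-yn-1-one | C#CC(=O)[C@H]1COC(C)(C)O1
F6 | step 4 | (1R,5R)-6-{[(4R)-2,2-dimethyl-1,3-dioxolan-4-yl]carbonyl}-3-methoxy-8-oxabicyclo[3.2.1]octa-3,6-dien-2-one | O1[C@H]2C(C(=O)[C@H]3COC(C)(C)O3)=C[C@@H]1C(=O)C(OC)=C2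
F7 | step 11 | 3,4-diol: compound 20 lacking the 2-methylbutanoyl group (free 4-OH syn to O8, 3-OH anti) | O1[C@H]2[C@H](C(=C)[C@H]3COC(C)(C)O3)C[C@@H]1[C@H](C)[C@@](O)(C(=C)C[C@@H](C)O[Si](C)(C)C(C)(C)C)[C@H]2O
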